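**Retrosynthetic overview**

1. Labels used throughout: C1 = carboxyl carbon, C2 = its α-carbon, ring O1–O2–C3–C4–C5–C6 (O2 on C3, O1 on C6), C7–C18 = chain from C6. The plan rests on ring atoms C3–C4–C5–C6 with their two C–O bonds being a masked (E,E)-1,3-diene plus O2, and on the cis relation of C2 (on C3) and C7 (on C6), which is what suprafacial dioxygen addition to that diene gives.
2. Target 23 ⇒ methyl ester 21 ⇒ aldehyde 16 + farnesyl ylide 19 (Wittig at C7=C8, then diimide). The three trisubstituted chain alkenes, which singlet oxygen would attack, are attached last.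
3. 16 ⇒ 1,2-dioxane 12 (C1 alcohol to ester, C7 acetate to aldehyde) ⇒ 3,6-dihydro-1,2-dioxine 11 (diimide on C4=C5).
4. 11 ⇒ singlet-oxygen [4+2] on the hydroxy dienyl acetate 10. The only ring of the molecule is formed here, together with O2–C3, O1–C6, the quaternary C6 and the C3 centre.
5. 10 ⇒ vinylogous Horner–Wadsworth–Emmons union of aldehyde 4 (from methyl (R)-3-hydroxy-2-methylpropanoate 1, the source of C2) with phosphonate 5.

Key step: step 7

Assumption: phosphonate 5 and (2E,6E)-farnesyl bromide 17 are bought as single geometric isomers; the mixed geometry formed at C7=C8 in step 13 does not matter because that bond is saturated in step 14.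

**Route**

Step 1
Reactants: 1 methyl (R)-3-hydroxy-2-methylpropanoate
Product: 2 methyl (2R)-3-[(tert-butyldimethylsilyl)oxy]-2-methylpropanoate
Conditions: TBSCl, imidazole, CH2Cl2, 0 °C → rt
Reagents that add atoms: tert-butyldimethylsilyl chloride, CC(C)(C)[Si](C)(C)Cl
Why: Standard silyl ether formation at the primary alcohol under imidazole buffering, which leaves the α-stereocentre (the future C2) untouched.

Step 2
Reactants: 2 methyl (2R)-3-[(tert-butyldimethylsilyl)oxy]-2-methylpropanoate
Product: 4 (2R)-3-[(tert-butyldimethylsilyl)oxy]-2-methylpropanal, via aluminium hemiacetal 3 (not isolated)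
Conditions: i-Bu2AlH (1.1 equiv), CH2Cl2, −78 °C; MeOH, then aq. potassium sodium tartrate
Reagents that add atoms: none
Why: Partial ester reduction with i-Bu2AlH stops at the tetrahedral aluminium hemiacetal 3 at −78 °C and releases the aldehyde only on quench; the crude aldehyde is used at once so that the α-centre does not epimerise.

Step 3
Reactants: 4 (2R)-3-[(tert-butyldimethylsilyl)oxy]-2-methylpropanal; 5 ethyl (E)-4-(diethoxyphosphoryl)-2-methylbut-2-enoate
Product: 7 ethyl (2E,4E,6S)-7-[(tert-butyldimethylsilyl)oxy]-2,6-dimethylhepta-2,4-dienoate, via lithiated phosphonate 6 (not isolated)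
Conditions: 5, LiN(SiMe3)2 (slightly less than 5), THF, −78 °C; then 4, −78 → 0 °C
Reagents that add atoms: none
Why: Vinylogous Horner–Wadsworth–Emmons olefination in which the phosphonate anion reacts at its phosphorus-bearing carbon to form the new C3=C4 alkene with E geometry (thermodynamic control of the oxaphosphetane pathway) while the E geometry at C5=C6 comes from the reagent; the absence of excess base and the low temperature protect the C2 centre.

Step 4
Reactants: 7 ethyl (2E,4E,6S)-7-[(tert-butyldimethylsilyl)oxy]-2,6-dimethylhepta-2,4-dienoate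
Product: 8 (2E,4E,6S)-7-[(tert-butyldimethylsilyl)oxy]-2,6-dimethylhepta-2,4-dien-1-ol
Conditions: i-Bu2AlH (2.3 equiv), CH2Cl2, −78 °C; aq. potassium sodium tartrate
Reagents that add atoms: none
Why: 1,2-Reduction of the conjugated ester by i-Bu2AlH gives the dienylic alcohol (C7–OH) without touching the diene or the silyl ether.

Step 5
Reactants: 8 (2E,4E,6S)-7-[(tert-butyldimethylsilyl)oxy]-2,6-dimethylhepta-2,4-dien-1-ol
Product: 9 (2E,4E,6S)-7-[(tert-butyldimethylsilyl)oxy]-2,6-dimethylhepta-2,4-dien-1-yl acetate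
Conditions: Ac2O, pyridine, DMAP (cat.), CH2Cl2, 0 °C → rt
Reagents that add atoms: acetic anhydride, CC(=O)OC(C)=O
Why: DMAP-catalysed acylation; the acetate masks C7–OH through the oxidation of C1 and, being electron-withdrawing, lowers the ene reactivity of the C5=C6 alkene toward singlet oxygen.

Step 6
Reactants: 9 (2E,4E,6S)-7-[(tert-butyldimethylsilyl)oxy]-2,6-dimethylhepta-2,4-dien-1-yl acetate
Product: 10 (2E,4E,6S)-7-hydroxy-2,6-dimethylhepta-2,4-dien-1-yl acetate
Conditions: HF·pyridine, pyridine, THF, 0 °C → rt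
Reagents that add atoms: none
Why: Fluoride-mediated desilylation under pyridine buffering frees the C1 hydroxyl without hydrolysing or ionising the dienylic acetate.

Step 7
Reactants: 10 (2E,4E,6S)-7-hydroxy-2,6-dimethylhepta-2,4-dien-1-yl acetate
Product: 11 {(3R,6S)-6-[(2R)-1-hydroxypropan-2-yl]-3-methyl-3,6-dihydro-1,2-dioxin-3-yl}methyl acetate (acetoxymethyl and hydroxypropyl groups cis)
Conditions: O2, tetraphenylporphyrin (cat.), visible light (white LED), CH2Cl2, −30 °C
Reagents that add atoms: dioxygen (as singlet oxygen), O=O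
Why: Sensitised O2 gives singlet oxygen, which adds to the s-cis conformer of the (E,E)-diene in a concerted suprafacial [4+2] (hetero-Diels–Alder) reaction that forms O2–C3 and O1–C6 together; the closest known reaction type is the dye-sensitised photooxygenation of acyclic 1,3-dienes to 3,6-dihydro-1,2-dioxines, including dienes with a fully substituted terminus. The six-membered ring is closed by this intermolecular cycloaddition itself, both oxygens arriving on one diene face. The quaternary C6 is fixed relative to C3 by the diene geometry: the two outside groups (C2 on C3 and the acetoxymethyl C7 on C6) must end cis, and the inside hydrogen and methyl likewise. C3 is set relative to the bought C2 centre by π-facial choice: in the conformer with C2–H eclipsing C3=C4, oxygen should enter on the hydroxymethyl side, anti to the C2 methyl, steered by O–H···O2 hydrogen bonding in a non-donor solvent at low temperature. The step needs periselectivity over the ene reaction at the inside C6 methyl, which is kept in check by the deactivating allylic acetate and the cold non-polar medium, and it needs facial selectivity, which rests only on the free hydroxyl and is expected to be modest. The cis-dioxine of opposite face and any ene hydroperoxides would be removed by chromatography here or after step 8.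

Step 8
Reactants: 11 {(3R,6S)-6-[(2R)-1-hydroxypropan-2-yl]-3-methyl-3,6-dihydro-1,2-dioxin-3-yl}methyl acetate
Product: 12 {(3R,6S)-6-[(2R)-1-hydroxypropan-2-yl]-3-methyl-1,2-dioxan-3-yl}methyl acetate
Conditions: KO2CN=NCO2K (excess, in portions), AcOH, MeOH/CH2Cl2, 0 °C → rt
Reagents that add atoms: none
Why: Diimide reduction, a concerted syn transfer of H2 to the ring C4=C5 alkene that leaves the O–O bond intact (catalytic hydrogenation would cleave it); the slightly acidic medium avoids base-induced fragmentation of the dihydrodioxine, and no stereocentre is created.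

Step 9
Reactants: 12 {(3R,6S)-6-[(2R)-1-hydroxypropan-2-yl]-3-methyl-1,2-dioxan-3-yl}methyl acetate
Product: 14 (2S)-2-[(3S,6R)-6-(acetoxymethyl)-6-methyl-1,2-dioxan-3-yl]propanoic acid, via aldehyde 13 (not isolated)
Conditions: TEMPO (cat.), PhI(OAc)2 (2.5 equiv), MeCN/H2O (1:1), 0 °C → rt
Reagents that add atoms: water, O
Why: Oxoammonium (TEMPO/PhI(OAc)2) oxidation takes the primary alcohol through aldehyde 13 and its hydrate to the acid under near-neutral conditions, so the β-peroxy aldehyde neither eliminates nor epimerises at C2 before it is oxidised further.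

Step 10
Reactants: 14 (2S)-2-[(3S,6R)-6-(acetoxymethyl)-6-methyl-1,2-dioxan-3-yl]propanoic acid
Product: 15 methyl (2S)-2-[(3S,6R)-6-(hydroxymethyl)-6-methyl-1,2-dioxan-3-yl]propanoate
Conditions: HCl (0.5 M in MeOH), rt
Reagents that add atoms: methanol, CO
Why: Fischer esterification of the acid and acid-catalysed methanolysis (transesterification) of the acetate occur in one operation; dialkyl peroxides tolerate dilute acid, and no base meets the β-peroxy ester, which could open by E1cB elimination.

Step 11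
Reactants: 15 methyl (2S)-2-[(3S,6R)-6-(hydroxymethyl)-6-methyl-1,2-dioxan-3-yl]propanoate
Product: 16 methyl (2S)-2-[(3S,6R)-6-formyl-6-methyl-1,2-dioxan-3-yl]propanoate
Conditions: Dess–Martin periodinane, CH2Cl2, 0 °C → rt
Reagents that add atoms: none
Why: Dess–Martin oxidation of the neopentyl-type primary alcohol gives the non-enolisable α-peroxy aldehyde under mild non-basic conditions that the peroxide and the ester tolerate.

Step 12
Reactants: 17 (2E,6E)-1-bromo-3,7,11-trimethyldodeca-2,6,10-triene (farnesyl bromide)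
Product: 18 [(2E,6E)-3,7,11-trimethyldodeca-2,6,10-trien-1-yl]triphenylphosphonium bromide
Conditions: PPh3, MeCN, rt, dark
Reagents that add atoms: triphenylphosphine, c1ccc(cc1)P(c1ccccc1)c1ccccc1
Why: SN2 quaternisation of the phosphine by the primary allylic bromide (phosphonium salt formation) at room temperature should proceed without allylic transposition or E/Z isomerisation.

Step 13
Reactants: 16 methyl (2S)-2-[(3S,6R)-6-formyl-6-methyl-1,2-dioxan-3-yl]propanoate; 18 [(2E,6E)-3,7,11-trimethyldodeca-2,6,10-trien-1-yl]triphenylphosphonium bromide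
Product: 20 methyl (2S)-2-{(3S,6R)-6-methyl-6-[(3E,7E)-4,8,12-trimethyltrideca-1,3,7,11-tetraen-1-yl]-1,2-dioxan-3-yl}propanoate (E/Z mixture at the new alkene), via farnesylidene ylide 19 (not isolated)
Conditions: 18, NaN(SiMe3)2 (slightly less than 18), THF, −78 °C; then 16, −78 → 0 °C
Reagents that add atoms: none
Why: Wittig olefination of the non-enolisable aldehyde with the semi-stabilised allylic ylide forms C7=C8; the ylide is too weak a base to deprotonate C2 of the ester, 1,2-dioxanes tolerate phosphorus ylides, and the geometry of the new alkene is irrelevant.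

Step 14
Reactants: 20 methyl (2S)-2-{(3S,6R)-6-methyl-6-[(3E,7E)-4,8,12-trimethyltrideca-1,3,7,11-tetraen-1-yl]-1,2-dioxan-3-yl}propanoate
Product: 21 methyl (2S)-2-{(3S,6S)-6-methyl-6-[(3E,7E)-4,8,12-trimethyltrideca-3,7,11-trien-1-yl]-1,2-dioxan-3-yl}propanoate
Conditions: KO2CN=NCO2K (in portions, followed by NMR), AcOH, MeOH/CH2Cl2, 0 °C
Reagents that add atoms: none
Why: Chemoselective diimide reduction: the concerted syn H2 transfer is markedly faster at the 1,2-disubstituted C7=C8 bond of the activated conjugated diene than at trisubstituted alkenes, so portionwise addition stopped at consumption of the diene should leave the three chain alkenes and the O–O bond untouched.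

Step 15
Reactants: 21 methyl (2S)-2-{(3S,6S)-6-methyl-6-[(3E,7E)-4,8,12-trimethyltrideca-3,7,11-trien-1-yl]-1,2-dioxan-3-yl}propanoate
Product: 23 (2S)-2-{(3S,6S)-6-methyl-6-[(3E,7E)-4,8,12-trimethyltrideca-3,7,11-trien-1-yl]-1,2-dioxan-3-yl}propanoic acid, via lithium carboxylate 22 (not isolated)
Conditions: LiOH, THF/H2O (3:1), 0 °C; then 0.5 M HCl to pH 3
Reagents that add atoms: lithium hydroxide, [Li+].[OH-]
Why: Ester saponification at 0 °C, where hydroxide attack at the unhindered methyl ester should outpace deprotonation at C2, so the β-peroxy linkage and the C2 centre survive; acidification frees the acid.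

**Compound list**

1 | methyl (R)-3-hydroxy-2-methylpropanoate | COC(=O)[C@H](C)CO | starting material
2 | methyl (2R)-3-[(tert-butyldimethylsilyl)oxy]-2-methylpropanoate | COC(=O)[C@H](C)CO[Si](C)(C)C(C)(C)C | intermediate
3 | {(2R)-3-[(tert-butyldimethylsilyl)oxy]-1-methoxy-2-methylpropoxy}bis(2-methylpropyl)alane (aluminium hemiacetal) | COC(O[Al](CC(C)C)CC(C)C)[C@H](C)CO[Si](C)(C)C(C)(C)C | intermediate (not isolated)
4 | (2R)-3-[(tert-butyldimethylsilyl)oxy]-2-methylpropanal | O=C[C@H](C)CO[Si](C)(C)C(C)(C)C | intermediate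
5 | ethyl (E)-4-(diethoxyphosphoryl)-2-methylbut-2-enoate | CCOC(=O)/C(C)=C/CP(=O)(OCC)OCC | starting material
6 | lithium salt of the phosphonate anion of 5 | [Li+].CCOC(=O)/C(C)=C/[CH-]P(=O)(OCC)OCC | intermediate (not isolated)
7 | ethyl (2E,4E,6S)-7-[(tert-butyldimethylsilyl)oxy]-2,6-dimethylhepta-2,4-dienoate | CCOC(=O)/C(C)=C/C=C/[C@H](C)CO[Si](C)(C)C(C)(C)C | intermediate
8 | (2E,4E,6S)-7-[(tert-butyldimethylsilyl)oxy]-2,6-dimethylhepta-2,4-dien-1-ol | OC/C(C)=C/C=C/[C@H](C)CO[Si](C)(C)C(C)(C)C | intermediate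
9 | (2E,4E,6S)-7-[(tert-butyldimethylsilyl)oxy]-2,6-dimethylhepta-2,4-dien-1-yl acetate | CC(=O)OC/C(C)=C/C=C/[C@H](C)CO[Si](C)(C)C(C)(C)C | intermediate
10 | (2E,4E,6S)-7-hydroxy-2,6-dimethylhepta-2,4-dien-1-yl acetate | CC(=O)OC/C(C)=C/C=C/[C@H](C)CO | intermediate
11 | {(3R,6S)-6-[(2R)-1-hydroxypropan-2-yl]-3-methyl-3,6-dihydro-1,2-dioxin-3-yl}methyl acetate | CC(=O)OC[C@@]1(C)C=C[C@@H]([C@H](C)CO)OO1 | intermediate
12 | {(3R,6S)-6-[(2R)-1-hydroxypropan-2-yl]-3-methyl-1,2-dioxan-3-yl}methyl acetate | CC(=O)OC[C@@]1(C)CC[C@@H]([C@H](C)CO)OO1 | intermediate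
13 | {(3R,6S)-3-methyl-6-[(2S)-1-oxopropan-2-yl]-1,2-dioxan-3-yl}methyl acetate | CC(=O)OC[C@@]1(C)CC[C@@H]([C@H](C)C=O)OO1 | intermediate (not isolated)
14 | (2S)-2-[(3S,6R)-6-(acetoxymethyl)-6-methyl-1,2-dioxan-3-yl]propanoic acid | CC(=O)OC[C@@]1(C)CC[C@@H]([C@H](C)C(=O)O)OO1 | intermediate
15 | methyl (2S)-2-[(3S,6R)-6-(hydroxymethyl)-6-methyl-1,2-dioxan-3-yl]propanoate | OC[C@@]1(C)CC[C@@H]([C@H](C)C(=O)OC)OO1 | intermediate
16 | methyl (2S)-2-[(3S,6R)-6-formyl-6-methyl-1,2-dioxan-3-yl]propanoate | O=C[C@@]1(C)CC[C@@H]([C@H](C)C(=O)OC)OO1 | intermediate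
17 | (2E,6E)-1-bromo-3,7,11-trimethyldodeca-2,6,10-triene | CC(C)=CCC/C(C)=C/CC/C(C)=C/CBr | starting material
18 | [(2E,6E)-3,7,11-trimethyldodeca-2,6,10-trien-1-yl]triphenylphosphonium bromide | CC(C)=CCC/C(C)=C/CC/C(C)=C/C[P+](c1ccccc1)(c1ccccc1)c1ccccc1.[Br-] | intermediate
19 | [(2E,6E)-3,7,11-trimethyldodeca-2,6,10-trien-1-ylidene]triphenylphosphorane | CC(C)=CCC/C(C)=C/CC/C(C)=C/C=P(c1ccccc1)(c1ccccc1)c1ccccc1 | intermediate (not isolated)
20 | methyl (2S)-2-{(3S,6R)-6-methyl-6-[(3E,7E)-4,8,12-trimethyltrideca-1,3,7,11-tetraen-1-yl]-1,2-dioxan-3-yl}propanoate | CC(C)=CCC/C(C)=C/CC/C(C)=C/C=C[C@@]1(C)CC[C@@H]([C@H](C)C(=O)OC)OO1 | intermediate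
21 | methyl (2S)-2-{(3S,6S)-6-methyl-6-[(3E,7E)-4,8,12-trimethyltrideca-3,7,11-trien-1-yl]-1,2-dioxan-3-yl}propanoate | CC(C)=CCC/C(C)=C/CC/C(C)=C/CC[C@@]1(C)CC[C@@H]([C@H](C)C(=O)OC)OO1 | intermediate
22 | lithium (2S)-2-{(3S,6S)-6-methyl-6-[(3E,7E)-4,8,12-trimethyltrideca-3,7,11-trien-1-yl]-1,2-dioxan-3-yl}propanoate | [Li+].CC(C)=CCC/C(C)=C/CC/C(C)=C/CC[C@@]1(C)CC[C@@H]([C@H](C)C(=O)[O-])OO1 | intermediate (not isolated)
23 | (2S)-2-{(3S,6S)-6-methyl-6-[(3E,7E)-4,8,12-trimethyltrideca-3,7,11-trien-1-yl]-1,2-dioxan-3-yl}propanoic acid | CC(C)=CCC/C(C)=C/CC/C(C)=C/CC[C@@]1(C)CC[C@@H]([C@H](C)C(=O)O)OO1 | target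

The CIP letter at the quaternary ring carbon changes between 11–20 and 21–23 only because the priority of its substituents changes; its spatial arrangement is the same throughout.

**Totals**

Total step count: 15. Longest linear sequence: 14 steps (steps 1–11 and 13–15, from 1 to 23).

**Steps most likely to fail**

Step 7. The ene reaction at the inside C6 methyl may outrun the cycloaddition because the s-cis conformer is thinly populated, and the remote hydroxyl may discriminate the two diene faces poorly, so that the wanted cis-dioxine becomes a minor component. The fallback replaces the cycloaddition by a stepwise polar ring closure; it sets out from aldehyde 4 and returns to the route at 12.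
- Re-face Brown allylation of 4 with (+)-Ipc2B(allyl) (Et2O, −78 °C; then NaOH/H2O2) should give the 2,3-syn homoallylic alcohol (2R,3R)-1-[(tert-butyldimethylsilyl)oxy]-2-methylhex-5-en-3-ol F1.
- MsCl/Et3N converts it into (2R,3R)-1-[(tert-butyldimethylsilyl)oxy]-2-methylhex-5-en-3-yl methanesulfonate F2.
- Cross-metathesis with 2-methylallyl acetate (second-generation Grubbs catalyst, CH2Cl2, 40 °C) gives the trisubstituted allylic acetate (5R,6R)-7-[(tert-butyldimethylsilyl)oxy]-2,6-dimethyl-5-(methanesulfonyloxy)hept-2-en-1-yl acetate F3, whose alkene geometry is immaterial.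
- Mukaiyama–Isayama peroxidation (Co(acac)2, O2, Et3SiH, 1,2-dichloroethane, rt) places the peroxide on the tertiary carbon C6 to give (5R,6R)-7-[(tert-butyldimethylsilyl)oxy]-2,6-dimethyl-5-(methanesulfonyloxy)-2-[(triethylsilyl)peroxy]heptyl acetate F4 as both C6 epimers.
- n-Bu4NF in THF (0 °C → rt) removes both silyl groups, and the freed peroxide anion displaces the C3 mesylate with inversion (6-exo-tet). This gives 12 together with its C6 epimer {(3S,6S)-6-[(2R)-1-hydroxypropan-2-yl]-3-methyl-1,2-dioxan-3-yl}methyl acetate F5, which is removed by chromatography.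
- C3 is then set by the reagent-controlled allylation and the SN2 inversion rather than by a facial preference, at the price of no control at C6.

Step 14. Diimide may not stop at C7=C8: the trisubstituted C9=C10 of the conjugated diene or the remote trisubstituted alkenes may be saturated before the hindered C7=C8 bond is consumed, giving over-reduced material that is hard to separate. The fallback forms the C8–C9 bond by B-alkyl Suzuki–Miyaura coupling, so that no chain alkene has to be reduced; it sets out from aldehyde 16 and returns at 21.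
- Wittig methylenation of 16 (Ph3PCH3Br, NaN(SiMe3)2, THF, −78 → 0 °C) gives the vinyl dioxane methyl (2S)-2-[(3S,6R)-6-ethenyl-6-methyl-1,2-dioxan-3-yl]propanoate F6.
- Hydroboration with 9-BBN (THF, 0 °C → rt) gives the B-alkyl borane methyl (2S)-2-{(3S,6S)-6-[2-(9-borabicyclo[3.3.1]nonan-9-yl)ethyl]-6-methyl-1,2-dioxan-3-yl}propanoate F7, used in solution.
- Coupling with the vinyl iodide (1E,5E)-1-iodo-2,6,10-trimethylundeca-1,5,9-triene F10 (PdCl2(dppf), AsPh3, aq. Cs2CO3, DMF/THF, rt) gives 21 directly.
- The iodide is prepared from geranyl bromide. Alkylation of lithiated 1-(trimethylsilyl)propyne (n-BuLi, THF, −78 °C) gives trimethyl[(5E)-6,10-dimethylundeca-5,9-dien-1-yn-1-yl]silane F8. K2CO3/MeOH gives (5E)-6,10-dimethylundeca-5,9-dien-1-yne F9. Negishi carboalumination–iodination (AlMe3, Cp2ZrCl2, CH2Cl2; then I2) sets the E trisubstituted vinyl iodide.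
- The tolerance of the O–O bond toward the borane and the palladium catalyst is the open point of this fallback.

Step 13. The semi-stabilised ylide may add sluggishly to the neopentyl-type α-peroxy aldehyde and instead attack the O–O bond or decompose, leaving the aldehyde unconverted. The fallback is a sulfone-based Julia–Kocienski olefination; it sets out from aldehyde 16, with the partner made from bromide 17, and returns at 20.
- Bromide 17 with 1-phenyl-1H-tetrazole-5-thiol and K2CO3 in acetone gives the sulfide 1-phenyl-5-{[(2E,6E)-3,7,11-trimethyldodeca-2,6,10-trien-1-yl]sulfanyl}-1H-tetrazole F11.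
- Oxidation with (NH4)6Mo7O24·4H2O (cat.) and H2O2 in EtOH (0 °C → rt) gives the sulfone 1-phenyl-5-{[(2E,6E)-3,7,11-trimethyldodeca-2,6,10-trien-1-yl]sulfonyl}-1H-tetrazole F12.
- KN(SiMe3)2 is added to a mixture of the sulfone and 16 in THF at −78 °C (Barbier mode). The more nucleophilic sulfonyl carbanion adds to the aldehyde, and Smiles rearrangement and loss of SO2 and the tetrazolone give 20.

**Further compounds**

F1 | step 7 | (2R,3R)-1-[(tert-butyldimethylsilyl)oxy]-2-methylhex-5-en-3-ol | C=CC[C@H]([C@H](C)CO[Si](C)(C)C(C)(C)C)O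
F2 | step 7 | (2R,3R)-1-[(tert-butyldimethylsilyl)oxy]-2-methylhex-5-en-3-yl methanesulfonate | C=CC[C@H]([C@H](C)CO[Si](C)(C)C(C)(C)C)OS(C)(=O)=O
F3 | step 7 | (5R,6R)-7-[(tert-butyldimethylsilyl)oxy]-2,6-dimethyl-5-(methanesulfonyloxy)hept-2-en-1-yl acetate | CC(=O)OCC(C)=CC[C@H]([C@H](C)CO[Si](C)(C)C(C)(C)C)OS(C)(=O)=O
F4 | step 7 | (5R,6R)-7-[(tert-butyldimethylsilyl)oxy]-2,6-dimethyl-5-(methanesulfonyloxy)-2-[(triethylsilyl)peroxy]heptyl acetate | CC(=O)OCC(C)(OO[Si](CC)(CC)CC)CC[C@H]([C@H](C)CO[Si](C)(C)C(C)(C)C)OS(C)(=O)=O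
F5 | step 7 | {(3S,6S)-6-[(2R)-1-hydroxypropan-2-yl]-3-methyl-1,2-dioxan-3-yl}methyl acetate | CC(=O)OC[C@]1(C)CC[C@@H]([C@H](C)CO)OO1
F6 | step 14 | methyl (2S)-2-[(3S,6R)-6-ethenyl-6-methyl-1,2-dioxan-3-yl]propanoate | C=C[C@@]1(C)CC[C@@H]([C@H](C)C(=O)OC)OO1
F7 | step 14 | methyl (2S)-2-{(3S,6S)-6-[2-(9-borabicyclo[3.3.1]nonan-9-yl)ethyl]-6-methyl-1,2-dioxan-3-yl}propanoate | C1CC2CCCC(C1)B2CC[C@@]1(C)CC[C@@H]([C@H](C)C(=O)OC)OO1
F8 | step 14 | trimethyl[(5E)-6,10-dimethylundeca-5,9-dien-1-yn-1-yl]silane | CC(C)=CCC/C(C)=C/CCC#C[Si](C)(C)C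
F9 | step 14 | (5E)-6,10-dimethylundeca-5,9-dien-1-yne | CC(C)=CCC/C(C)=C/CCC#C
F10 | step 14 | (1E,5E)-1-iodo-2,6,10-trimethylundeca-1,5,9-triene | CC(C)=CCC/C(C)=C/CC/C(C)=C/I
F11 | step 13 | 1-phenyl-5-{[(2E,6E)-3,7,11-trimethyldodeca-2,6,10-trien-1-yl]sulfanyl}-1H-tetrazole | CC(C)=CCC/C(C)=C/CC/C(C)=C/CSc1nnnn1-c1ccccc1
F12 | step 13 | 1-phenyl-5-{[(2E,6E)-3,7,11-trimethyldodeca-2,6,10-trien-1-yl]sulfonyl}-1H-tetrazole | CC(C)=CCC/C(C)=C/CC/C(C)=C/CS(=O)(=O)c1nnnn1-c1ccccc1
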